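**Retrosynthetic overview**
1. The target comes from its bis(methyl ether) by O-demethylation in the last step.
2. Key disconnection is the Ar–CH2 bond. It leads back to 3,5-dimethoxyphenyl 3-oxotetracosanoate, whose aryl group moves from O to C with loss of CO2 (new nickel catalysis).
3. The aryl β-keto ester comes from 3,5-dimethoxyphenol and docosanoylketene, which is released from docosanoyl Meldrum's acid.
4. Docosanoyl Meldrum's acid comes from behenic acid (C22, supplies C2'–C23') and Meldrum's acid (supplies C1').
5. No ring is formed. The benzene ring is bought with the phenol, and the dioxanedione ring is only a carrier that is destroyed.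

Assumption: the target has no stereocentre and is achiral, so no enantiomer has to be chosen and no stereocontrol is needed; species bound to the nickel catalyst within its cycle are described in words and carry no compound number.

**Step 1**
Reactants: 1 behenic acid (docosanoic acid)
Product: 2 docosanoyl chloride
Conditions: (COCl)2 (1.3 equiv), DMF (cat.), CH2Cl2, 0 → 35 °C
Reagents that add atoms: oxalyl chloride, ClC(=O)C(=O)Cl
Why: Acid chloride formation through the catalytic Vilsmeier-type chloroiminium salt is general for saturated fatty acids, and 1 carries no other functional group and no stereocentre.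

**Step 2**
Reactants: 2 docosanoyl chloride; 3 Meldrum's acid (2,2-dimethyl-1,3-dioxane-4,6-dione)
Product: 4 5-(1-hydroxydocosylidene)-2,2-dimethyl-1,3-dioxane-4,6-dione (enol form of docosanoyl Meldrum's acid)
Conditions: pyridine (2.2 equiv), CH2Cl2, 0 → 25 °C; 1 M HCl wash
Reagents that add atoms: none
Why: C-acylation of the very acidic Meldrum's acid with an acid chloride and pyridine (Oikawa–Yonemitsu acylation) is routine for long-chain acyl chlorides, stops at the hydrogen-bonded enol, and forms no stereocentre.

**Step 3**
Reactants: 4 5-(1-hydroxydocosylidene)-2,2-dimethyl-1,3-dioxane-4,6-dione; 5 3,5-dimethoxyphenol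
Product: 7 3,5-dimethoxyphenyl 3-oxotetracosanoate, via docosanoylketene 6 (not isolated)
Conditions: toluene, 110 °C, 3 h
Reagents that add atoms: none
Why: Thermal retro-[4+2] fragmentation of the acyl Meldrum's acid gives acylketene 6, which the phenol O–H traps (acylketene trapping) under neutral, acid-free conditions that hold back Pechmann-type closure, and no stereocentre is formed.

**Step 4**
Reactants: 7 3,5-dimethoxyphenyl 3-oxotetracosanoate
Product: 8 1-(3,5-dimethoxyphenyl)tricosan-2-one
Conditions: Ni(cod)2 (10 mol %), dcypt (3,4-bis(dicyclohexylphosphino)thiophene, 12 mol %), m-xylene, 125 °C, Ar, 7 added by syringe pump over 8 h, no base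
Reagents that add atoms: none
Why: Proposed new method: a base-free nickel-catalysed CO2-extrusion α-arylation of an aryl β-keto ester, in which electron-rich zerovalent nickel on the chelating dialkylbisphosphine adds oxidatively into the C(aryl)–O bond of 7 (carbonyl-assisted five-centre transition state, with the two meta methoxy groups inductively withdrawing at that carbon), the divalent aryl nickel β-keto carboxylate loses CO2 fast and irreversibly through a six-membered transition state to give only the terminal CH2 nickel enolate, and C–C reductive elimination forms the Ar–CH2 bond and returns zerovalent nickel; the kinetically easier C(acyl)–O insertion is reversible and should stay a dead end because its decarbonylation is slower than CO2 loss on the productive path, slow addition keeps the acidic CH2 of unreacted 7 from protonating the enolate or chelating divalent nickel, and one aryl group per enolate without base rules out diarylation and wrong-side arylation; the closest known reaction types are the palladium-catalysed decarboxylative allylation and benzylation of allyl and benzyl β-keto esters (Tsuji–Saegusa and Tunge type), the nickel-catalysed α-arylation of ketones with aryl pivalates using the same ligand class, and the nickel-catalysed CO2 extrusion from aryl carbamates to anilines, none of which transfers an aryl group from a β-keto ester oxygen to the enolate carbon.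

**Step 5**
Reactants: 8 1-(3,5-dimethoxyphenyl)tricosan-2-one
Product: 10 5-(2'-oxotricosyl)resorcinol, via bis(dibromoboryl) ether 9 (not isolated)
Conditions: BBr3 (4 equiv), CH2Cl2, 0 → 25 °C; then H2O, 0 °C
Reagents that add atoms: none
Why: Lewis-acid aryl methyl ether cleavage (O-coordination of BBr3, then SN2 attack of bromide on methyl) gives aryloxydibromoborane 9, which water hydrolyses to the diphenol, while the saturated ketone only binds extra BBr3 reversibly and the meta arrangement excludes benzofuran closure.

**Compound list**
1 | behenic acid (docosanoic acid) | CCCCCCCCCCCCCCCCCCCCCC(=O)O | starting material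
2 | docosanoyl chloride | CCCCCCCCCCCCCCCCCCCCCC(=O)Cl | intermediate
3 | Meldrum's acid (2,2-dimethyl-1,3-dioxane-4,6-dione) | CC1(C)OC(=O)CC(=O)O1 | starting material
4 | 5-(1-hydroxydocosylidene)-2,2-dimethyl-1,3-dioxane-4,6-dione | CCCCCCCCCCCCCCCCCCCCCC(O)=C1C(=O)OC(C)(C)OC1=O | intermediate
5 | 3,5-dimethoxyphenol | COc1cc(O)cc(OC)c1 | starting material
6 | docosanoylketene (tetracos-1-ene-1,3-dione) | CCCCCCCCCCCCCCCCCCCCCC(=O)C=C=O | intermediate
7 | 3,5-dimethoxyphenyl 3-oxotetracosanoate | CCCCCCCCCCCCCCCCCCCCCC(=O)CC(=O)Oc1cc(OC)cc(OC)c1 | intermediate
8 | 1-(3,5-dimethoxyphenyl)tricosan-2-one | CCCCCCCCCCCCCCCCCCCCCC(=O)Cc1cc(OC)cc(OC)c1 | intermediate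
9 | 1-[3,5-bis(dibromoboryloxy)phenyl]tricosan-2-one | CCCCCCCCCCCCCCCCCCCCCC(=O)Cc1cc(OB(Br)Br)cc(OB(Br)Br)c1 | intermediate
10 | 5-(2'-oxotricosyl)resorcinol, 1-(3,5-dihydroxyphenyl)tricosan-2-one (achiral) | CCCCCCCCCCCCCCCCCCCCCC(=O)Cc1cc(O)cc(O)c1 | target

Total step count: 5. Longest linear sequence: 5 steps (1 → 2 → 4 → 7 → 8 → 10).

**Steps most likely to fail**

**Step 4 (the proposed new step).**
- Risk: insertion into the C(aryl)–O bond of a non-fused, unhindered aryl ester may be too slow.
- Risk: C(acyl)–O chemistry could then take over, with decarbonylation and CO poisoning of the catalyst.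
- Risk: the acidic 1,3-dicarbonyl may protonate the enolate or lock divalent nickel in an O,O-chelate.
- Risk: at 125 °C the ester may lose phenol 5 back to ketene 6, or close to a coumarin.
- Fallback (known chemistry): it sets out from 2 and comes back at 8. Commercial 3,5-dimethoxybenzyl bromide F1 is treated with Zn dust and LiCl in THF at 25 °C to give (3,5-dimethoxybenzyl)zinc bromide F2. This is acylated with docosanoyl chloride 2 under Pd(PPh3)4 (2 mol %) in THF at 0 → 25 °C (Negishi acylation of a benzylic zinc reagent). The benzyl–acyl bond is made instead of the aryl–CH2 bond, and 8 is delivered directly.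

**Step 3.**
- Risk: the very electron-rich phenol may react at carbon, or the hot product may cyclise.
- Risk: traces of water turn ketene 6 into the methyl ketone.
- Fallback: it sets out from 2 and comes back at 7. The ester C–O bond is made first and the C–C bond second, at room temperature. Meldrum's acid 3 and phenol 5 are heated in toluene at 100 °C to give the half ester 3-(3,5-dimethoxyphenoxy)-3-oxopropanoic acid F3. Its magnesium enolate (MgCl2, Et3N, THF–MeCN, 0 → 25 °C) is C-acylated with 2 (magnesium malonate acylation, Masamune–Brooks and Rathke type). This gives 2-[(3,5-dimethoxyphenoxy)carbonyl]-3-oxotetracosanoic acid F4, which decarboxylates on work-up with 1 M HCl to 7.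

**Step 5.**
- Risk: cleavage of the second methyl ether may be incomplete.
- Risk: BBr3 may promote condensation of the resorcinol ring with the ketone.
- Fallback: it sets out from 2 and comes back at 10. The protecting group is changed so that the last step is a neutral hydrogenolysis. Commercial 3,5-bis(benzyloxy)benzyl bromide F5 is converted with Zn dust and LiCl (THF, 25 °C) into [3,5-bis(benzyloxy)benzyl]zinc bromide F6. Acylation with 2 under Pd(PPh3)4 (2 mol %, THF, 0 → 25 °C) gives 1-[3,5-bis(benzyloxy)phenyl]tricosan-2-one F7. H2 (1 atm) over Pd/C (10 wt %) in THF–EtOH at 25 °C removes both benzyl groups without touching the homobenzylic ketone and gives 10.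

**Further compounds**
F1 | step 4 | 3,5-dimethoxybenzyl bromide | COc1cc(CBr)cc(OC)c1
F2 | step 4 | (3,5-dimethoxybenzyl)zinc bromide | COc1cc(C[Zn]Br)cc(OC)c1
F3 | step 3 | 3-(3,5-dimethoxyphenoxy)-3-oxopropanoic acid | COc1cc(OC(=O)CC(=O)O)cc(OC)c1
F4 | step 3 | 2-[(3,5-dimethoxyphenoxy)carbonyl]-3-oxotetracosanoic acid | CCCCCCCCCCCCCCCCCCCCCC(=O)C(C(=O)O)C(=O)Oc1cc(OC)cc(OC)c1
F5 | step 5 | 3,5-bis(benzyloxy)benzyl bromide | BrCc1cc(OCc2ccccc2)cc(OCc2ccccc2)c1
F6 | step 5 | [3,5-bis(benzyloxy)benzyl]zinc bromide | Br[Zn]Cc1cc(OCc2ccccc2)cc(OCc2ccccc2)c1
F7 | step 5 | 1-[3,5-bis(benzyloxy)phenyl]tricosan-2-one | CCCCCCCCCCCCCCCCCCCCCC(=O)Cc1cc(OCc2ccccc2)cc(OCc2ccccc2)c1
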